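**Retrosynthetic overview**

1. The target is the C3'–C3''' biaryl cross-dimer of (2S)-naringenin and (2R,3R)-aromadendrin. Both halves are the same 5,7-dihydroxy-2-arylchroman-4-one and differ only at C3 (H or OH); C2 has the same spatial arrangement in both, the S and R labels differing only through the CIP ranks.
2. Disconnections, last to first: six O-benzyl groups (hydrogenolysis); the biaryl bond C3'–C3''' (Suzuki–Miyaura coupling of two monomers); in the flavanone half, a C3–O bond that is absent from the target and is cut with SmI2 after it has controlled C2.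
3. Both halves therefore come from one monomer, the 3'-bromo dihydroflavonol 10. Its ring C is closed in one flask by forming C4–C4a and O1–C2, a [3+3] union of ring A as a C,O-dinucleophile with a (2R,3S)-glycidic morpholine amide as a 1,3-dielectrophile.
4. Feature that makes this possible: in ring A the phenol oxygen O1 and the ortho ring carbon C4a (flanked by two phloroglucinol oxygens) are 1,3-related and can be charged together as an ortho-lithiated phenoxide. They face the acyl carbon C4 and the benzylic carbon C2 (para to the C4' oxygen of ring B), which is held in a temporary oxirane C2–O–C3.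
5. Order of ring formation: rings A and B are bought; temporary oxirane (step 2); ring C of the monomer (step 4); the biaryl bond then joins the two halves (step 7).

Key step: step 4

Assumption: 1, 2 and 5 are taken as catalogue chemicals (2 is otherwise one Arbuzov step from 4-(chloroacetyl)morpholine and P(OEt)3), and the sense of induction in step 2 is taken from the analogous lanthanide–BINOL epoxidation of chalcones.

**Route**

Step 1
Reactants: 1 4-(benzyloxy)-3-bromobenzaldehyde; 2 diethyl [2-(morpholin-4-yl)-2-oxoethyl]phosphonate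
Product: 3 (E)-3-[4-(benzyloxy)-3-bromophenyl]-1-(morpholin-4-yl)prop-2-en-1-one
Conditions: LiCl, DBU, MeCN, rt
Reagents that add atoms: none
Why: Horner–Wadsworth–Emmons olefination under Masamune–Roush conditions, in which the lithium-chelated amide phosphonate is deprotonated by DBU and the stabilised carbanion should give the (E)-enamide, the aryl bromide and the benzyl ether being inert.

Step 2
Reactants: 3 (E)-3-[4-(benzyloxy)-3-bromophenyl]-1-(morpholin-4-yl)prop-2-en-1-one
Product: 4 {(2R,3S)-3-[4-(benzyloxy)-3-bromophenyl]oxiran-2-yl}(morpholin-4-yl)methanone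
Conditions: Sm(O-i-Pr)3 (10 mol %), (S)-BINOL (10 mol %), Ph3As=O (10 mol %), t-BuOOH (1.5 equiv), 4 Å MS, THF, rt
Reagents that add atoms: tert-butyl hydroperoxide, CC(C)(C)OO
Why: Lanthanide–BINOL catalysed asymmetric nucleophilic epoxidation of an α,β-unsaturated amide, in which the trans oxirane follows from the E alkene and both stereocentres are set by the chiral samarium peroxide, the (S)-BINOL complex being expected to deliver the (2R,3S) oxirane (the antipodal ligand is taken if the first run shows the opposite sense).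

Step 3
Reactants: 5 3,5-bis(benzyloxy)phenol
Product: 6 3,5-bis(benzyloxy)-2-iodophenol
Conditions: NIS (1.0 equiv), CH2Cl2, −40 → 0 °C
Reagents that add atoms: N-iodosuccinimide, O=C1CCC(=O)N1I
Why: Electrophilic aromatic iodination of an electron-rich phenol, which should go ortho to the free hydroxyl at C2 because C4 lies between two benzyloxy groups and is more hindered, any 4-iodo isomer being removed by chromatography.

Step 4
Reactants: 6 3,5-bis(benzyloxy)-2-iodophenol; 4 {(2R,3S)-3-[4-(benzyloxy)-3-bromophenyl]oxiran-2-yl}(morpholin-4-yl)methanone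
Product: 10 (2R,3R)-5,7-bis(benzyloxy)-2-[4-(benzyloxy)-3-bromophenyl]-3-hydroxy-2,3-dihydro-4H-chromen-4-one, via dilithio phenoxide 7 (not isolated), via aminal alkoxide 8 (not isolated), via epoxy ketone 9 (not isolated)
Conditions: 6 (1.2 equiv), t-BuLi (3.0 equiv to 6), THF, −78 °C; then 4 (1.0 equiv), −78 → −20 °C; then CF3CO2H (6 equiv), −78 °C → rt
Reagents that add atoms: none
Why: Iodine–lithium exchange on the lithium phenoxide of 6 gives the C,O-dianion 7, whose aryl carbon adds to the morpholine amide of 4 to form the stable aminal alkoxide 8 (bond C4–C4a, no over-addition), and CF3CO2H then collapses 8 to the 2'-hydroxy epoxy ketone 9, whose phenol oxygen opens the protonated oxirane at the benzylic carbon (bond O1–C2). The closest known reaction types are the addition of organolithiums to α,β-epoxy morpholine or Weinreb amides to give epoxy ketones and the acid-promoted cyclisation of 2'-hydroxychalcone epoxides to trans-dihydroflavonols, here run in one flask as a [3+3] annulation. Ring C closes in the 6-endo-tet mode at the oxirane carbon that becomes C2. C3 keeps the configuration set by the catalyst in step 2 because its C–O bond is never broken, and C2 is set relative to it, by inversion at the benzylic oxirane carbon in the SN2-like limit and by the preference for the 2,3-trans diequatorial ring in the ion-pair limit, both of which lead to (2R,3R). The step needs 6-endo opening instead of 5-exo opening at the carbon next to the carbonyl (the benzofuranone pathway) and no 1,2-acyl shift, which the substrate secures through the benzyloxy group para to the benzylic carbon on ring B (it directs C–O cleavage to C2 under acid), the hydrogen bond that holds the phenol beside the carbonyl, and a counter-ion of low nucleophilicity. At the first stage the aryl bromide, the oxirane and the benzyl ethers should not react at −78 °C, since the doubly ortho-oxygenated aryllithium is too stabilised to exchange with the aryl bromide and should add to the amide carbonyl faster than it opens the oxirane.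

Step 5
Reactants: 10 (2R,3R)-5,7-bis(benzyloxy)-2-[4-(benzyloxy)-3-bromophenyl]-3-hydroxy-2,3-dihydro-4H-chromen-4-one
Product: 11 (2S)-5,7-bis(benzyloxy)-2-[4-(benzyloxy)-3-bromophenyl]-2,3-dihydro-4H-chromen-4-one
Conditions: SmI2 (2.2 equiv), THF/MeOH (10:1), −78 °C
Reagents that add atoms: none
Why: Reductive cleavage of the α-hydroxyl of a ketone by SmI2 (two single-electron transfers through the ketyl to the samarium enolate, which methanol should protonate at −78 °C before the ring oxygen can be expelled), so that C3 becomes CH2 while C2 is untouched and is now named S, aryl bromides and benzyl ethers not being reduced in the absence of HMPA.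

Step 6
Reactants: 11 (2S)-5,7-bis(benzyloxy)-2-[4-(benzyloxy)-3-bromophenyl]-2,3-dihydro-4H-chromen-4-one
Product: 12 (2S)-5,7-bis(benzyloxy)-2-[4-(benzyloxy)-3-(4,4,5,5-tetramethyl-1,3,2-dioxaborolan-2-yl)phenyl]-2,3-dihydro-4H-chromen-4-one
Conditions: B2pin2 (1.2 equiv), Pd(dppf)Cl2 (5 mol %), KOAc (3 equiv), 1,4-dioxane, 80 °C
Reagents that add atoms: bis(pinacolato)diboron, CC1(C)OB(OC1(C)C)B1OC(C)(C)C(C)(C)O1
Why: Miyaura borylation (oxidative addition of zerovalent palladium into the C–Br bond, acetate-assisted transmetallation with the diboron, reductive elimination), in which the weak base KOAc should leave the base-labile C2 centre intact.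

Step 7
Reactants: 12 (2S)-5,7-bis(benzyloxy)-2-[4-(benzyloxy)-3-(4,4,5,5-tetramethyl-1,3,2-dioxaborolan-2-yl)phenyl]-2,3-dihydro-4H-chromen-4-one; 10 (2R,3R)-5,7-bis(benzyloxy)-2-[4-(benzyloxy)-3-bromophenyl]-3-hydroxy-2,3-dihydro-4H-chromen-4-one
Product: 13 (2R,3R)-5,7-bis(benzyloxy)-2-{2,2'-bis(benzyloxy)-5'-[(2S)-5,7-bis(benzyloxy)-4-oxochroman-2-yl]biphenyl-5-yl}-3-hydroxychroman-4-one
Conditions: Pd(OAc)2 (5 mol %), SPhos (10 mol %), K3PO4 (2 equiv), toluene/H2O (10:1), 40 °C, argon
Reagents that add atoms: none
Why: Suzuki–Miyaura cross-coupling, in which the electron-rich biaryl phosphine should allow two ortho-alkoxy partners to couple at 40 °C, a temperature at which the phosphate base is not expected to open ring C of either half, so that all three stereocentres are carried through unchanged and the doubly ortho-substituted biaryl remains free to rotate.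

Step 8
Reactants: 13 (2R,3R)-5,7-bis(benzyloxy)-2-{2,2'-bis(benzyloxy)-5'-[(2S)-5,7-bis(benzyloxy)-4-oxochroman-2-yl]biphenyl-5-yl}-3-hydroxychroman-4-one
Product: 14 (2R,3R)-2-{2,2'-dihydroxy-5'-[(2S)-5,7-dihydroxy-4-oxochroman-2-yl]biphenyl-5-yl}-3,5,7-trihydroxychroman-4-one
Conditions: H2 (1 atm), Pd/C (10 %), EtOAc/MeOH (1:1), rt
Reagents that add atoms: none
Why: Hydrogenolysis of six aryl benzyl ethers over palladium on carbon under neutral conditions, which should leave the two chromanone carbonyls, the benzylic C2–O1 bonds and all three stereocentres untouched if the reaction is stopped at full debenzylation.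

**Compound list**

1 | 4-(benzyloxy)-3-bromobenzaldehyde | O=Cc1ccc(OCc2ccccc2)c(Br)c1 | starting material
2 | diethyl [2-(morpholin-4-yl)-2-oxoethyl]phosphonate | CCOP(=O)(OCC)CC(=O)N1CCOCC1 | starting material
3 | (E)-3-[4-(benzyloxy)-3-bromophenyl]-1-(morpholin-4-yl)prop-2-en-1-one | O=C(/C=C/c1ccc(OCc2ccccc2)c(Br)c1)N1CCOCC1 | intermediate
4 | {(2R,3S)-3-[4-(benzyloxy)-3-bromophenyl]oxiran-2-yl}(morpholin-4-yl)methanone | O=C(N1CCOCC1)[C@@H]1O[C@H]1c1ccc(OCc2ccccc2)c(Br)c1 | intermediate
5 | 3,5-bis(benzyloxy)phenol | Oc1cc(OCc2ccccc2)cc(OCc2ccccc2)c1 | starting material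
6 | 3,5-bis(benzyloxy)-2-iodophenol | Oc1cc(OCc2ccccc2)cc(OCc2ccccc2)c1I | intermediate
7 | lithium 3,5-bis(benzyloxy)-2-lithiophenoxide | [Li]Oc1cc(OCc2ccccc2)cc(OCc2ccccc2)c1[Li] | intermediate
8 | dilithium salt (carbinol alkoxide and phenoxide) of [2,4-bis(benzyloxy)-6-hydroxyphenyl]{(2R,3S)-3-[4-(benzyloxy)-3-bromophenyl]oxiran-2-yl}(morpholin-4-yl)methanol, carbinol carbon undefined | [Li]OC(N1CCOCC1)(c1c(O[Li])cc(OCc2ccccc2)cc1OCc1ccccc1)[C@@H]1O[C@H]1c1ccc(OCc2ccccc2)c(Br)c1 | intermediate
9 | [2,4-bis(benzyloxy)-6-hydroxyphenyl]{(2R,3S)-3-[4-(benzyloxy)-3-bromophenyl]oxiran-2-yl}methanone | O=C(c1c(O)cc(OCc2ccccc2)cc1OCc1ccccc1)[C@@H]1O[C@H]1c1ccc(OCc2ccccc2)c(Br)c1 | intermediate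
10 | (2R,3R)-5,7-bis(benzyloxy)-2-[4-(benzyloxy)-3-bromophenyl]-3-hydroxy-2,3-dihydro-4H-chromen-4-one | Brc1cc(ccc1OCc1ccccc1)[C@H]1Oc2cc(OCc3ccccc3)cc(OCc3ccccc3)c2C(=O)[C@@H]1O | intermediate
11 | (2S)-5,7-bis(benzyloxy)-2-[4-(benzyloxy)-3-bromophenyl]-2,3-dihydro-4H-chromen-4-one | Brc1cc(ccc1OCc1ccccc1)[C@H]1Oc2cc(OCc3ccccc3)cc(OCc3ccccc3)c2C(=O)C1 | intermediate
12 | (2S)-5,7-bis(benzyloxy)-2-[4-(benzyloxy)-3-(4,4,5,5-tetramethyl-1,3,2-dioxaborolan-2-yl)phenyl]-2,3-dihydro-4H-chromen-4-one | CC1(C)OB(OC1(C)C)c1cc(ccc1OCc1ccccc1)[C@H]1Oc2cc(OCc3ccccc3)cc(OCc3ccccc3)c2C(=O)C1 | intermediate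
13 | (2R,3R)-5,7-bis(benzyloxy)-2-{2,2'-bis(benzyloxy)-5'-[(2S)-5,7-bis(benzyloxy)-4-oxochroman-2-yl]biphenyl-5-yl}-3-hydroxychroman-4-one | O=C1C[C@@H](c2ccc(OCc3ccccc3)c(-c3cc([C@H]4Oc5cc(OCc6ccccc6)cc(OCc6ccccc6)c5C(=O)[C@@H]4O)ccc3OCc3ccccc3)c2)Oc2cc(OCc3ccccc3)cc(OCc3ccccc3)c21 | intermediate
14 | (2R,3R)-2-{2,2'-dihydroxy-5'-[(2S)-5,7-dihydroxy-4-oxochroman-2-yl]biphenyl-5-yl}-3,5,7-trihydroxychroman-4-one | O=C1C[C@@H](c2ccc(O)c(-c3cc([C@H]4Oc5cc(O)cc(O)c5C(=O)[C@@H]4O)ccc3O)c2)Oc2cc(O)cc(O)c21 | target

**Step count**

Total step count: 8. Longest linear sequence: 7 steps (1, 2, 4, 5, 6, 7, 8); step 3 is the only side branch, and monomer 10 enters twice (steps 5 and 7).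

**Steps most likely to fail**

Step 4. The oxirane may open at the carbon next to the carbonyl (5-exo closure), or it may ionise at the benzylic carbon and undergo 1,2-acyl migration; trans selectivity at C2 may also be incomplete.

Step 5. The samarium enolate may expel the ring oxygen (retro-oxa-Michael opening of ring C and loss of the C2 configuration), or the ketone may be reduced further. The fallback sets out from 9, isolated in step 4 by quenching the flask with aqueous NH4Cl at −78 °C in place of the acid. (PhSe)2 with NaBH4 and AcOH in EtOH (0 °C) should cleave the C–O bond next to the carbonyl reductively and leave the benzylic C–O bond intact, giving the aldol (3R)-3-[4-(benzyloxy)-3-bromophenyl]-1-[2,4-bis(benzyloxy)-6-hydroxyphenyl]-3-hydroxypropan-1-one F1. An intramolecular Mitsunobu etherification (PPh3, DIAD, THF, 0 °C) then closes ring C with inversion at the benzylic carbon. The fallback returns to the route at 11.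

Step 7. The aqueous base may open ring C (epimerisation at C2 of either half, enolisation at C3 of the dihydroflavonol half), and 12 may undergo protodeboronation. The fallback sets out from 11. Stannylation with (Me3Sn)2 and Pd(PPh3)4 (toluene, 100 °C) should give (2S)-5,7-bis(benzyloxy)-2-[4-(benzyloxy)-3-(trimethylstannyl)phenyl]-2,3-dihydro-4H-chromen-4-one F2. A base-free Stille coupling of F2 with 10 (Pd(PPh3)4, CuI, DMF, 50 °C) then forms the biaryl bond under neutral conditions. The fallback returns to the route at 13.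

**Further compounds**

F1 | step 5 | (3R)-3-[4-(benzyloxy)-3-bromophenyl]-1-[2,4-bis(benzyloxy)-6-hydroxyphenyl]-3-hydroxypropan-1-one | O=C(c1c(O)cc(OCc2ccccc2)cc1OCc1ccccc1)C[C@@H](O)c1ccc(OCc2ccccc2)c(Br)c1
F2 | step 7 | (2S)-5,7-bis(benzyloxy)-2-[4-(benzyloxy)-3-(trimethylstannyl)phenyl]-2,3-dihydro-4H-chromen-4-one | C[Sn](C)(C)c1cc(ccc1OCc1ccccc1)[C@H]1Oc2cc(OCc3ccccc3)cc(OCc3ccccc3)c2C(=O)C1
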